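The ratio I wanted was how much of the open intermediate goes to target against how much goes elsewhere, set-up by set-up.

    open intermediate → solvolysis product (k1 = 8.2 s⁻¹)
    substrate → open intermediate (k2 = 0.16 s⁻¹)
    second nucleophile + open intermediate → other capture product (k3 = 18000 M⁻¹ s⁻¹)
    first nucleophile + open intermediate → target (k4 = 6900 M⁻¹ s⁻¹)
    first nucleophile → decomposed reagent (k5 = 0.017 s⁻¹)
    open intermediate + capture agent → trapped intermediate (k6 = 190 M⁻¹ s⁻¹)

| setting | theta | beta | gamma | zeta |
|---|---|---|---|---|
| substrate | 0.0020 M | 0.0020 M | 0.0020 M | 0.0020 M |
| first nucleophile | 2.00 mM | 2.00 mM | 2.00 mM | 2.00 mM |
| second nucleophile | 1.00 mM | 1.00 mM (fed, over 0.800 min) | 1.00 mM | 1.00 mM |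
| capture agent | 0.600 mM | 0.600 mM | 0.600 mM | 0.600 mM |
| remark | a single well-mixed tank run continuously and read at steady state, 1.0 min in it on average | a stirred flask in which second nucleophile is dosed at a steady rate over 0.800 min without added volume, worked up at 1.0 min | one stirred flow tank at steady state, fed with the mixture as stated, mean residence time 10.0 min | everything together in a closed stirred flask, run for 1.0 min |
| time |  | 1.0 min |  | 1.0 min |

1. the set-up with the highest amount of target at the outlet or at the end, in percent of the substrate put in ("none" if the first two lie within 2 percentage points) (theta / beta / gamma / zeta / none)
2. amount of target at the outlet or at the end, in percent of the substrate put in, theta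
3. amount of target at the outlet or at the end, in percent of the substrate put in, beta
4. amount of target at the outlet or at the end, in percent of the substrate put in, gamma
5. amount of target at the outlet or at the end, in percent of the substrate put in, zeta

- the stated concentrations are those of everything mixed, before any reaction; amounts are the same in each set-up
- the feed brings no volume worth counting
- run time (beta): 1.0 min

I wrote each capture as a pseudo-first-order rate: b for the first nucleophile, d for the second nucleophile, c for the capture agent, and w for solvolysis. At the charged amounts these were:

b = 13.8 s⁻¹, d = 18.0 s⁻¹, c = 0.114 s⁻¹, w = 8.2 s⁻¹

Their sum, 40.1 s⁻¹, is far faster than the opening of substrate at 0.16 s⁻¹, so I treated the open intermediate as a quasi-steady state.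

s = b / (w + b + d + c) = 34.4% at the charge

This s is the capture share, the target-forming rate over the sum of the rates that remove the open intermediate.

I bracketed beta by hand. For a ceiling I set d to zero and kept b at its charge. For a floor I kept d at its charge and cut b to half, a loss I judged generous:

ceiling 62.4%, floor 20.8%

The mean life of substrate by its opening step is 6.25 s, and in that time the dosing brings in 0.130 mM of second nucleophile. Using that amount for d in both limits narrowed them, but to an estimate and no longer to strict bounds:

ceiling 56.4%, floor 39.3%

I stopped there by hand; both nucleophiles keep moving.

The forecast named beta, with 23.2% for theta, 48% for beta, 7.7% for gamma and 34.6% for zeta, on the ground that “dosing second nucleophile keeps it scarce during that burst”. Its beta figure stood inside my bracket.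

The simulation gave 23.2% for theta, 7.65% for gamma and 34.6% for zeta, while beta came highest at 47.4%.

Between beta and gamma the largest single effect is the path from first nucleophile to decomposed reagent, a part of the gap and not all of it: with that path struck out, gamma's shortfall against beta went from 40 percentage points to 14 points. I then carried the share, 34.4% at the charge, to theta. Its tank held 0.761 mM of first nucleophile, and since 30.7% of the substrate charged left as other capture product, it held 0.386 mM of second nucleophile.

s = 25.6%

On the 90.6% of substrate no longer present as substrate, that made 23.2%, and theta read 23.2%.

Its constants are invented; the run is a simulation.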